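Retrosynthesis: the oxepane O–C3 bond is cut first (oxygen removed from between C3 and C16), giving a cyclohexanone ring B (C1, C2, C3, C16, C15, C14); then C6=C7 (metathesis), C4–C5 (allylboration), C9–C8 (C-glycosylation), C11=C12 and C10–C11 (aldol condensation, acylation), C1–C10 (epoxide opening) and C3–C4 (2,3-Wittig shift), back to (R)-carvone.
Enabling feature: without the ring oxygen, C3 is an all-carbon quaternary α-carbon (methyl, C2, C4) of the C16 ketone, the other α-carbon C15 is only secondary, and the only other carbonyl (C13) is conjugated with C11=C12 in ring A; the hindered tertiary ether can therefore be made by a retentive carbon-to-oxygen shift.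
Forward order: ring B is the carvone ring; the tetrahydrofuran is annulated as a trans-fused lactone; ring A is closed by a Hagemann-type aldol condensation; the oxonane by ring-closing metathesis; ring B is expanded to the oxepane last.
Stereochemistry: C14 from (R)-carvone; C15 by trans methylation; C3 by a suprafacial 2,3-shift from a C1 carbinol; C2 and C1 by directed epoxidation and trans-diaxial opening; C10 by equilibration to the cis-fused lactone.
C9 by convex-face attack on an oxocarbenium ion; C4 by reagent-controlled allylboration; C7 by convex-face dihydroxylation; C6 by hydroxyl-directed reduction; the C3–O bond by retention in the key step.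

Key step: step 24

Assumption: atom numbers are those of the target skeleton (ether oxygen between C2 and C9, oxepane oxygen between C3 and C16). Carbinol centres that are later oxidised or ionised (C16 in 3–22, C9 and C13 in 18–22, C13 and C16 in 33 and 34) need no control and carry no descriptor in the SMILES where no single epimer is expected. C10 of 13 and 15 equilibrates and is drawn as the epimer that cyclises.

Step 1
Reactants: 1 (R)-carvone
Product: 2 (5R,6S)-6-methylcarvone
Conditions: LiN(iPr)2, THF, −78 °C; MeI, −78 to 0 °C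
Reagents that add atoms: iodomethane, CI
Why: Alkylation of the kinetic α′-enolate; iodomethane enters anti to the neighbouring isopropenyl group, which sets C15 with its methyl trans to the C14 substituent.

Step 2
Reactants: 2 (5R,6S)-6-methylcarvone
Product: 3 (1R,5R,6S)-6-methylcarveol
Conditions: NaBH4, CeCl3·7H2O, MeOH, −78 to 0 °C
Reagents that add atoms: none
Why: Luche 1,2-reduction takes C16 to the alcohol level so that the later organolithium and base steps cannot attack it or epimerise C15; axial hydride attack should give the carbinol cis to isopropenyl, a centre that is oxidised again in step 16.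

Step 3
Reactants: 3 (1R,5R,6S)-6-methylcarveol
Product: 4 C16 silyl ether
Conditions: TBSOTf, 2,6-lutidine, CH2Cl2, 0 °C
Reagents that add atoms: tert-butyldimethylsilyl triflate, CC(C)(C)[Si](C)(C)OS(=O)(=O)C(F)(F)F
Why: Silyl ether formation protects the C16 hydroxyl and stops it from directing the epoxidation of step 8.

Step 4
Reactants: 4 C16 silyl ether
Product: 5 transposed enone (C1 ketone, C2=C3)
Conditions: CrO3, 3,5-dimethylpyrazole, CH2Cl2, −20 °C
Reagents that add atoms: chromium trioxide, O=[Cr](=O)=O
Why: Allylic oxidation of a trisubstituted cyclohexene at the ring methylene next to its CH= carbon (C1), the regiochemistry known from the oxidation of steroidal 5-enes to 7-ketones; no stereocentre is created.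

Step 5
Reactants: 5 transposed enone
Product: 6 C1 allylic alcohol
Conditions: NaBH4, CeCl3·7H2O, MeOH, −78 °C
Reagents that add atoms: none
Why: Luche reduction; axial delivery of hydride to the C1 carbonyl should give the pseudo-equatorial alcohol trans to the adjacent isopropenyl group, the centre that later steers C3.

Step 6
Reactants: 6 C1 allylic alcohol
Product: 7 C1 stannylmethyl ether
Conditions: KH, Bu3SnCH2I, THF, 0 °C to rt
Reagents that add atoms: tributyl(iodomethyl)stannane, CCCC[Sn](CI)(CCCC)CCCC
Why: Williamson etherification of the potassium alkoxide installs the stannylmethyl ether needed for the Wittig–Still rearrangement; no stereocentre changes.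

Step 7
Reactants: 7 C1 stannylmethyl ether
Product: 9 homoallylic alcohol (quaternary C3), via lithiomethyl ether 8 (not isolated)
Conditions: nBuLi, THF, −78 °C
Reagents that add atoms: none
Why: Tin–lithium exchange then 2,3-Wittig–Still rearrangement; the shift is suprafacial, so carbon C4 is delivered to C3 on the face of the former C1–O bond, which sets the quaternary centre (CH2OH trans to the C14 substituent, cis to the C15 methyl) and moves the alkene to C1=C2.

Step 8
Reactants: 9 homoallylic alcohol
Product: 10 epoxy alcohol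
Conditions: VO(acac)2 (cat.), tBuOOH, CH2Cl2, 0 °C to rt
Reagents that add atoms: tert-butyl hydroperoxide, CC(C)(C)OO
Why: Vanadium-catalysed hydroxyl-directed epoxidation of the homoallylic alcohol; oxygen is delivered syn to the CH2OH group, which is the face anti to isopropenyl, and the undirected isopropenyl alkene is left alone.

Step 9
Reactants: 10 epoxy alcohol
Product: 12 trans-fused lactone, via hydroxy ynol ether 11 (not isolated)
Conditions: HC≡COEt, nBuLi, THF, −78 °C; BF3·OEt2; then PPTS, wet CH2Cl2, rt
Reagents that add atoms: ethoxyacetylene, CCOC#C; water, O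
Why: Lewis-acid-assisted alkynylation of the epoxide (Yamaguchi type) by trans-diaxial attack at C1, the carbon not flanked by quaternary C3, then acid-catalysed hydration and lactonisation of the ynol ether; inversion at C1 puts C10 cis to the C14 substituent and leaves the C2 oxygen trans to C10.

Step 10
Reactants: 12 trans-fused lactone
Product: 13 C10-acetyl lactone
Conditions: LiN(SiMe3)2 (3.3 equiv), THF, −78 °C; MeC(O)N(OMe)Me, −78 to 0 °C
Reagents that add atoms: N-methoxy-N-methylacetamide, CC(=O)N(C)OC
Why: Claisen-type C-acylation of the lactone enolate by a Weinreb amide adds C11 and its methyl; C10 becomes a freely epimerising β-keto lactone centre.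

Step 11
Reactants: 13 C10-acetyl lactone
Product: 15 diketo lactone, via ozonide 14 (not isolated)
Conditions: O3, CH2Cl2, −78 °C; PPh3
Reagents that add atoms: ozone, [O-][O+]=O
Why: Ozonolysis of the only alkene, the 1,1-disubstituted isopropenyl group, gives the C13 methyl ketone (C12 is its methyl) without touching a stereocentre.

Step 12
Reactants: 15 diketo lactone
Product: 17 tetracyclic enone lactone, via ketol 16 (not isolated)
Conditions: pyrrolidine, AcOH, MeOH, 50 °C
Reagents that add atoms: none
Why: Amine-mediated intramolecular aldol condensation in the sense that gives Hagemann's ester: the enamine of the simple C13 methyl ketone adds through C12 to the β-keto lactone carbonyl C11 and water is lost; ring A is cis-fused because C10 and C13 are cis on ring B, and C10 settles as the cis-fused lactone epimer.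

Step 13
Reactants: 17 tetracyclic enone lactone
Product: 19 triacetate, via lactol triol 18 (not isolated)
Conditions: iBu2AlH, CH2Cl2, −78 °C; then pyridine, DMAP, Ac2O, −78 to 0 °C
Reagents that add atoms: acetic anhydride, CC(=O)OC(C)=O
Why: Hydride reduction of the lactone to the lactol and of the enone to the allylic alcohol, with acetylation in the same flask (Rychnovsky reductive acetylation), gives the anomeric acetate and keeps C13 as an inert ester; the new C9 and C13 centres are mixtures that are reset later.

Step 14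
Reactants: 19 triacetate
Product: 20 C9-methallyl tetrahydrofuran
Conditions: CH2=C(Me)CH2SiMe3, BF3·OEt2, CH2Cl2, −78 °C
Reagents that add atoms: trimethyl(2-methylallyl)silane, C=C(C)C[Si](C)(C)C
Why: Hosomi–Sakurai C-glycosylation: the anomeric acetate ionises to the oxocarbenium ion and the allylsilane adds to C9 from the convex face, anti to the cis-fused ring A (trans to C11), which gives the 2,5-cis tetrahydrofuran.

Step 15
Reactants: 20 C9-methallyl tetrahydrofuran
Product: 22 triol, via diol 21 (not isolated)
Conditions: K2CO3, MeOH, rt; then Bu4NF, THF, 50 °C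
Reagents that add atoms: none
Why: Ester methanolysis followed by fluoride desilylation frees the C13, C4 and C16 hydroxyls for a single oxidation.

Step 16
Reactants: 22 triol
Product: 23 keto enone aldehyde
Conditions: Dess–Martin periodinane, NaHCO3, CH2Cl2, rt
Reagents that add atoms: none
Why: Dess–Martin oxidation returns the C13 enone and the C16 ketone and gives the C4 aldehyde; the C15 hydrogen lies pseudo-equatorial, poorly aligned with the new carbonyl, and should not enolise under these non-basic conditions.

Step 17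
Reactants: 23 keto enone aldehyde
Product: 24 (4S)-homoallylic alcohol
Conditions: (−)-Ipc2B(allyl), Et2O, −78 °C; then H2NCH2CH2OH
Reagents that add atoms: (−)-B-allyldiisopinocampheylborane, C=CCB([C@@H]1C[C@@H]2C[C@H]([C@H]1C)C2(C)C)[C@@H]1C[C@@H]2C[C@H]([C@H]1C)C2(C)C
Why: Brown allylboration through a chair six-membered transition state under reagent control; the borane made from (+)-α-pinene should give the (S)-carbinol as it does with benzaldehyde and pivaldehyde, and the aldehyde reacts far faster than the hindered ketones.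

Step 18
Reactants: 24 (4S)-homoallylic alcohol
Product: 25 C4 silyl ether diene
Conditions: TBSOTf, 2,6-lutidine, CH2Cl2, −78 to 0 °C
Reagents that add atoms: tert-butyldimethylsilyl triflate, CC(C)(C)[Si](C)(C)OS(=O)(=O)C(F)(F)F
Why: Silylation of the hindered secondary alcohol with a non-nucleophilic base, which also blocks retro-aldol loss of the side chain.

Step 19
Reactants: 25 C4 silyl ether diene
Product: 26 (Z)-oxonene
Conditions: second-generation Grubbs catalyst (H2IMes)(PCy3)Cl2Ru=CHPh (10 mol %), CH2Cl2 (2 mM), 40 °C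
Reagents that add atoms: none
Why: Ring-closing metathesis of the monosubstituted and the 1,1-disubstituted alkene; the cis-2,5-disubstituted tetrahydrofuran holds the two chains close, and the nine-membered ring can only accommodate the (Z)-alkene.

Step 20
Reactants: 26 (Z)-oxonene
Product: 27 6,7-syn-diol
Conditions: OsO4 (5 mol %), N-methylmorpholine N-oxide, acetone/H2O, rt
Reagents that add atoms: N-methylmorpholine N-oxide, C[N+]1([O-])CCOCC1; water, O
Why: Upjohn dihydroxylation of the only electron-rich alkene; osmylation from the convex face of the oxonene, away from the carbocyclic core, should set C7 as (7S), and the cis-related C6 hydroxyl is corrected in the next two steps.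

Step 21
Reactants: 27 6,7-syn-diol
Product: 28 7-hydroxy-6-ketone
Conditions: Dess–Martin periodinane, NaHCO3, CH2Cl2, 0 °C
Reagents that add atoms: none
Why: Dess–Martin oxidation of the secondary C6 alcohol; the tertiary C7 alcohol cannot be oxidised.

Step 22
Reactants: 28 7-hydroxy-6-ketone
Product: 29 (6S,7S)-diol
Conditions: Me4NBH(OAc)3, AcOH/MeCN, −30 °C
Reagents that add atoms: none
Why: Hydroxyl-directed reduction (Evans–Saksena): hydride is delivered within the C7 alkoxyborohydride, which gives the trans 6,7-diol with C6 as (6S), and ketones without a neighbouring hydroxyl (C13, C16) are not reduced.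

Step 23
Reactants: 29 (6S,7S)-diol
Product: 30 bis-silyl ring B ketone
Conditions: TBSOTf (1.2 equiv), 2,6-lutidine, CH2Cl2, −78 °C
Reagents that add atoms: tert-butyldimethylsilyl triflate, CC(C)(C)[Si](C)(C)OS(=O)(=O)C(F)(F)F
Why: Selective silylation of the secondary C6 alcohol; the tertiary C7 alcohol is too hindered to react at low temperature.

Step 24
Reactants: 30 bis-silyl ring B ketone
Product: 32 seven-membered lactone, via Criegee adduct 31 (not isolated)
Conditions: mCPBA, NaHCO3, CH2Cl2, 0 °C to rt
Reagents that add atoms: 3-chloroperbenzoic acid, OOC(=O)c1cccc(Cl)c1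
Why: The peracid adds to the saturated C16 ketone to give Criegee adduct 31, whose C3–C16 bond, lying antiperiplanar to the O–O bond, shifts to oxygen as 3-chlorobenzoate leaves (Baeyer–Villiger oxidation; the closest precedent is the ring expansion of 2,2-disubstituted cyclohexanones to ε-caprolactones). The oxepanone ring arises by this 1,2-shift, a one-atom expansion of the cyclohexanone, and not by an etherification. C3 becomes the oxygen-bearing stereocentre with retention, because the shift is suprafacial at the migrating carbon. The step needs migration of C3 rather than C15; the tertiary-alkyl character of C3 (against secondary C15) and the relief of the 1,3-diaxial strain between C4 and the C15 methyl favour this. It also needs attack at C16 rather than at the enone; the conjugated C13 carbonyl and its electron-poor alkene react much more slowly with peracids, and no other alkene is left.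

Step 25
Reactants: 32 seven-membered lactone
Product: 33 lactol allylic alcohol
Conditions: iBu2AlH (3.5 equiv), CH2Cl2, −78 °C
Reagents that add atoms: none
Why: Hydride reduction stops at the aluminium hemiacetal (lactol) at low temperature and also reduces the enone carbonyl; both new carbinol centres are removed in the next two steps.

Step 26
Reactants: 33 lactol allylic alcohol
Product: 34 lactol enone
Conditions: MnO2, CH2Cl2, rt
Reagents that add atoms: none
Why: Manganese dioxide oxidation is selective for the allylic alcohol and restores the enone before the Lewis acid step, so that no allylic cation can form at C13.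

Step 27
Reactants: 34 lactol enone
Product: 35 bis-silyl oxepane
Conditions: Et3SiH, BF3·OEt2, CH2Cl2, −78 to −40 °C
Reagents that add atoms: none
Why: Ionic hydrogenation of the lactol: the Lewis acid generates the cyclic oxocarbenium ion and the silane reduces it to the C16 methylene of the oxepane; C3 and C15 are not involved.

Step 28
Reactants: 35 bis-silyl oxepane
Product: 36 triol
Conditions: HF·pyridine, pyridine/THF, 0 °C to rt
Reagents that add atoms: none
Why: Acidic fluoride desilylation frees the C4 and C6 hydroxyls without the base that could epimerise C14 next to the C13 ketone.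

Step 29
Reactants: 36 triol
Product: 37 target CNP0212231.3
Conditions: Ac2O, pyridine, DMAP (cat.), CH2Cl2, rt
Reagents that add atoms: acetic anhydride, CC(=O)OC(C)=O
Why: Nucleophile-catalysed acetylation esterifies the two secondary alcohols; the tertiary C7 alcohol does not react under these conditions.

Compound list
1 | (R)-carvone | CC1=CC[C@H](CC1=O)C(C)=C | starting material
2 | (5R,6S)-6-methylcarvone (C15 methyl trans to isopropenyl) | CC1=CC[C@@H](C(C)=C)[C@H](C)C1=O | intermediate
3 | (1R,5R,6S)-6-methylcarveol (C16–OH cis to isopropenyl) | CC1=CC[C@@H](C(C)=C)[C@H](C)[C@H]1O | intermediate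
4 | C16 TBS ether of 3 | CC1=CC[C@@H](C(C)=C)[C@H](C)[C@H]1O[Si](C)(C)C(C)(C)C | intermediate
5 | transposed enone (C1 ketone, C2=C3, 16-OTBS) | CC1=CC(=O)[C@@H](C(C)=C)[C@H](C)[C@H]1O[Si](C)(C)C(C)(C)C | intermediate
6 | C1 allylic alcohol (OH trans to isopropenyl) | CC1=C[C@H](O)[C@@H](C(C)=C)[C@H](C)[C@H]1O[Si](C)(C)C(C)(C)C | intermediate
7 | C1 (tributylstannyl)methyl ether | CC1=C[C@H](OC[Sn](CCCC)(CCCC)CCCC)[C@@H](C(C)=C)[C@H](C)[C@H]1O[Si](C)(C)C(C)(C)C | intermediate
8 | C1 lithiomethyl ether | CC1=C[C@H](OC[Li])[C@@H](C(C)=C)[C@H](C)[C@H]1O[Si](C)(C)C(C)(C)C | intermediate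
9 | homoallylic alcohol: quaternary C3 (methyl, CH2OH), C1=C2 | OC[C@]1(C)C=C[C@@H](C(C)=C)[C@H](C)[C@H]1O[Si](C)(C)C(C)(C)C | intermediate
10 | C1–C2 epoxide syn to CH2OH | OC[C@]1(C)[C@@H]2O[C@@H]2[C@@H](C(C)=C)[C@H](C)[C@H]1O[Si](C)(C)C(C)(C)C | intermediate
11 | hydroxy ynol ether (ethoxyethynyl at C1, hydroxyl at C2) | CCOC#C[C@@H]1[C@@H](O)[C@@](C)(CO)[C@H](O[Si](C)(C)C(C)(C)C)[C@@H](C)[C@@H]1C(C)=C | intermediate
12 | trans-fused γ-lactone (C2–O–C9(=O)–C10H2–C1) | O=C1O[C@@H]2[C@@H](C1)[C@@H](C(C)=C)[C@H](C)[C@@H](O[Si](C)(C)C(C)(C)C)[C@]2(C)CO | intermediate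
13 | C10-acetyl lactone | CC(=O)[C@@H]1C(=O)O[C@@H]2[C@@H]1[C@@H](C(C)=C)[C@H](C)[C@@H](O[Si](C)(C)C(C)(C)C)[C@]2(C)CO | intermediate
14 | ozonide of 13 | CC(=O)[C@@H]1C(=O)O[C@@H]2[C@@H]1[C@@H](C3(C)OOCO3)[C@H](C)[C@@H](O[Si](C)(C)C(C)(C)C)[C@]2(C)CO | intermediate
15 | diketo lactone (C14 acetyl) | CC(=O)[C@@H]1C(=O)O[C@@H]2[C@@H]1[C@@H](C(C)=O)[C@H](C)[C@@H](O[Si](C)(C)C(C)(C)C)[C@]2(C)CO | intermediate
16 | ketol (C11 tertiary alcohol, ring A closed) | O=C1O[C@@H]2[C@@H]3[C@@H](C(=O)CC(C)(O)[C@@H]31)[C@H](C)[C@@H](O[Si](C)(C)C(C)(C)C)[C@]2(C)CO | intermediate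
17 | tetracyclic enone lactone (rings A and B, lactone) | O=C1O[C@@H]2[C@@H]3[C@@H](C(=O)C=C(C)[C@@H]31)[C@H](C)[C@@H](O[Si](C)(C)C(C)(C)C)[C@]2(C)CO | intermediate
18 | lactol triol (C9 and C13 epimer mixtures) | OC1O[C@@H]2[C@@H]3[C@@H](C(O)C=C(C)[C@@H]31)[C@H](C)[C@@H](O[Si](C)(C)C(C)(C)C)[C@]2(C)CO | intermediate
19 | triacetate (anomeric C9, allylic C13, primary C4) | CC(=O)OC1O[C@@H]2[C@@H]3[C@@H](C(OC(C)=O)C=C(C)[C@@H]31)[C@H](C)[C@@H](O[Si](C)(C)C(C)(C)C)[C@]2(C)COC(C)=O | intermediate
20 | C9-methallyl tetrahydrofuran diacetate | C=C(C)C[C@H]1O[C@@H]2[C@@H]3[C@@H](C(OC(C)=O)C=C(C)[C@@H]31)[C@H](C)[C@@H](O[Si](C)(C)C(C)(C)C)[C@]2(C)COC(C)=O | intermediate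
21 | C4,C13-diol with 16-OTBS | C=C(C)C[C@H]1O[C@@H]2[C@@H]3[C@@H](C(O)C=C(C)[C@@H]31)[C@H](C)[C@@H](O[Si](C)(C)C(C)(C)C)[C@]2(C)CO | intermediate
22 | C4,C13,C16-triol | C=C(C)C[C@H]1O[C@@H]2[C@@H]3[C@@H](C(O)C=C(C)[C@@H]31)[C@H](C)[C@@H](O)[C@]2(C)CO | intermediate
23 | keto enone aldehyde (C16 ketone, C13 enone, C4 aldehyde) | C=C(C)C[C@H]1O[C@@H]2[C@@H]3[C@@H](C(=O)C=C(C)[C@@H]31)[C@H](C)C(=O)[C@]2(C)C=O | intermediate
24 | (4S)-homoallylic alcohol | C=C(C)C[C@H]1O[C@@H]2[C@@H]3[C@@H](C(=O)C=C(C)[C@@H]31)[C@H](C)C(=O)[C@]2(C)[C@@H](O)CC=C | intermediate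
25 | C4 TBS ether diene | C=C(C)C[C@H]1O[C@@H]2[C@@H]3[C@@H](C(=O)C=C(C)[C@@H]31)[C@H](C)C(=O)[C@]2(C)[C@@H](O[Si](C)(C)C(C)(C)C)CC=C | intermediate
26 | (Z)-oxonene (C6=C7) | CC(C)(C)[Si](C)(C)O[C@H]1C/C=C(C)\C[C@H]2O[C@@H]3[C@@H]4[C@@H](C(=O)C=C(C)[C@@H]42)[C@H](C)C(=O)[C@]13C | intermediate
27 | 6,7-syn-diol (6R,7S) | CC(C)(C)[Si](C)(C)O[C@H]1C[C@@H](O)[C@@](C)(O)C[C@H]2O[C@@H]3[C@@H]4[C@@H](C(=O)C=C(C)[C@@H]42)[C@H](C)C(=O)[C@]13C | intermediate
28 | 7-hydroxy-6-ketone | CC(C)(C)[Si](C)(C)O[C@H]1CC(=O)[C@@](C)(O)C[C@H]2O[C@@H]3[C@@H]4[C@@H](C(=O)C=C(C)[C@@H]42)[C@H](C)C(=O)[C@]13C | intermediate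
29 | (6S,7S)-diol | CC(C)(C)[Si](C)(C)O[C@H]1C[C@H](O)[C@@](C)(O)C[C@H]2O[C@@H]3[C@@H]4[C@@H](C(=O)C=C(C)[C@@H]42)[C@H](C)C(=O)[C@]13C | intermediate
30 | 4,6-bis-TBS carbocyclic C16 ketone (ring B cyclohexanone) | CC(C)(C)[Si](C)(C)O[C@H]1C[C@H](O[Si](C)(C)C(C)(C)C)[C@@](C)(O)C[C@H]2O[C@@H]3[C@@H]4[C@@H](C(=O)C=C(C)[C@@H]42)[C@H](C)C(=O)[C@]13C | intermediate
31 | Criegee adduct at C16 | CC(C)(C)[Si](C)(C)O[C@H]1C[C@H](O[Si](C)(C)C(C)(C)C)[C@@](C)(O)C[C@H]2O[C@@H]3[C@@H]4[C@@H](C(=O)C=C(C)[C@@H]42)[C@H](C)C(O)(OOC(=O)c5cccc(Cl)c5)[C@]13C | intermediate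
32 | seven-membered lactone (C16(=O)–O–C3) | CC(C)(C)[Si](C)(C)O[C@H]1C[C@H](O[Si](C)(C)C(C)(C)C)[C@@](C)(O)C[C@H]2O[C@@H]3[C@@H]4[C@@H](C(=O)C=C(C)[C@@H]42)[C@H](C)C(=O)O[C@]13C | intermediate
33 | lactol allylic alcohol (C16 and C13 epimer mixtures) | CC(C)(C)[Si](C)(C)O[C@H]1C[C@H](O[Si](C)(C)C(C)(C)C)[C@@](C)(O)C[C@H]2O[C@@H]3[C@@H]4[C@@H](C(O)C=C(C)[C@@H]42)[C@H](C)C(O)O[C@]13C | intermediate
34 | lactol enone | CC(C)(C)[Si](C)(C)O[C@H]1C[C@H](O[Si](C)(C)C(C)(C)C)[C@@](C)(O)C[C@H]2O[C@@H]3[C@@H]4[C@@H](C(=O)C=C(C)[C@@H]42)[C@H](C)C(O)O[C@]13C | intermediate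
35 | 4,6-bis-TBS oxepane | CC(C)(C)[Si](C)(C)O[C@H]1C[C@H](O[Si](C)(C)C(C)(C)C)[C@@](C)(O)C[C@H]2O[C@@H]3[C@@H]4[C@@H](C(=O)C=C(C)[C@@H]42)[C@H](C)CO[C@]13C | intermediate
36 | 4,6,7-triol | O[C@H]1C[C@H](O)[C@@](C)(O)C[C@H]2O[C@@H]3[C@@H]4[C@@H](C(=O)C=C(C)[C@@H]42)[C@H](C)CO[C@]13C | intermediate
37 | CNP0212231.3 (4,6-diacetate) | CC(=O)O[C@H]1C[C@H](OC(C)=O)[C@@](C)(O)C[C@H]2O[C@@H]3[C@@H]4[C@@H](C(=O)C=C(C)[C@@H]42)[C@H](C)CO[C@]13C | target

Total steps: 29. Longest linear sequence: 29 steps from (R)-carvone; the route is fully linear.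

Steps most likely to fail

Step 9. A Lewis-acid-induced hydride shift of the epoxide to a ketone, or opening at C2, may outrun alkynylation at the hindered C1, and closure of the strained trans-fused lactone may stall at the open hydroxy ester. The fallback brings in C9–C11 as one soft nucleophile without any Lewis acid, by the acetoacetic ester lactone synthesis. Epoxide 10 and the sodium enolate of methyl acetoacetate (NaOMe, MeOH, reflux) should give the hydroxy keto ester F1, which lactonises on warming with PPTS in toluene to the acetyl lactone. This fallback sets out from 10, bypasses 12 and returns to the route at 13.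

Step 24. The secondary carbon C15 may migrate in competition with C3, or the peracid may add so slowly to the hindered C16 carbonyl that oxidation at the enone takes over. The fallback keeps the same oxygen insertion but hands it to an enzyme. Ketone 30 would be incubated with a Baeyer–Villiger monooxygenase (cyclohexanone or phenylacetone monooxygenase variants, screened as whole cells or as isolated flavoenzyme with glucose and glucose dehydrogenase for NADPH recycling, air, buffer with cosolvent). The flavin hydroperoxide of these enzymes does not epoxidise electron-poor alkenes, and the migrating carbon is chosen by the active site and can be selected by screening. This fallback sets out from 30 and returns at 32; no new compound arises (F0).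

Step 7. The lithiomethyl ether may undergo the 1,2-shift or simple protonation instead of the 2,3-shift, because the new bond has to be made to a fully substituted alkene carbon next to the silyloxy-bearing C16. The fallback is a thermal sigmatropic route. Johnson–Claisen rearrangement of allylic alcohol 6 (MeC(OEt)3, cat. EtCO2H, 140 °C) should give the ethyl ester F2 with the same suprafacial transfer to C3. Saponification (LiOH, THF/H2O) gives the acid F3. Barton decarboxylative hydroxylation through the N-hydroxypyridine-2-thione ester F4 (O2, tBuSH, then P(OMe)3) removes the carboxyl carbon and leaves the hydroxymethyl group. This fallback sets out from 6 and returns at 9.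

Further compounds
F1 | step 9 | hydroxy keto ester (acetoacetate adduct at C1, free C2 hydroxyl) | CC(=O)C(C(=O)OC)[C@@H]1[C@@H](O)[C@@](C)(CO)[C@H](O[Si](C)(C)C(C)(C)C)[C@@H](C)[C@@H]1C(C)=C
F0 | step 24 | none | none
F2 | step 7 | ethyl ester from Johnson–Claisen rearrangement (C3–CH2CO2Et, C1=C2) | CCOC(=O)C[C@]1(C)C=C[C@@H](C(C)=C)[C@H](C)[C@H]1O[Si](C)(C)C(C)(C)C
F3 | step 7 | carboxylic acid (C3–CH2CO2H) | OC(=O)C[C@]1(C)C=C[C@@H](C(C)=C)[C@H](C)[C@H]1O[Si](C)(C)C(C)(C)C
F4 | step 7 | N-hydroxypyridine-2-thione ester of F3 | S=c2ccccn2OC(=O)C[C@]1(C)C=C[C@@H](C(C)=C)[C@H](C)[C@H]1O[Si](C)(C)C(C)(C)C
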